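**Plan**
1. Numbering: the quinone ring is C1(=O)–C2(OH)=C3(CH2CH(OAc)CH3)–C4(=O). It is fused through C4a/C8a to the benzenoid ring C5(OMe)–C6(OMe)–C7(H)–C8(OMe).
2. Enabling feature: apart from the shared C4a=C8a bond, the benzenoid ring is only the chain C5–C6–C7–C8, oxygenated at C5, C6 and C8. This is the carbon and oxygen pattern of a dienol ether of 4-methoxyacetoacetate, so C4a=C8a can be the free alkene of a benzoquinone that already carries the C2 oxygen and the C3 chain.
3. Cuts: the O-methyl adjustments at C2 and C8 come first. Then C4a–C5 and C8–C8a are cut together (diene plus bromobenzoquinone), then C–Br, then the ring–CH2 bond at C3 (aryllithium plus epoxide).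
4. Forward: the chain is joined to a trimethoxybenzene, and this arene is oxidised to the quinone ring and brominated. The benzenoid ring arises last by cycloaddition and aromatisation, followed by O-methylation at C8 and O-demethylation at C2.
5. Stereochemistry: the single (S) centre is bought as (S)-propylene oxide, and its C–O bond is never broken.

Key step: step 7

Remark on the chemistry: the silylation in step 6 is expected to give alkene isomers of the diene. The mixture is assumed to be usable as such, because the diene geometry and all sp3 centres of the adduct vanish on aromatisation.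

Step 1
Reactants: 1 1,2,4-trimethoxybenzene; 2 (S)-propylene oxide
Product: 4 (S)-1-(2,3,6-trimethoxyphenyl)propan-2-ol, via 2,3,6-trimethoxyphenyllithium 3 (not isolated)
Conditions: n-BuLi, THF, 0 °C to rt; then 2, BF3·OEt2, −78 °C; aq NH4Cl
Reagents that add atoms: none
Why: Directed ortho-metalation occurs at C3 of 1, the position flanked by two methoxy groups, and the BF3-activated epoxide is opened by SN2 attack at its unsubstituted CH2, so the oxygen-bearing centre of 2 is not involved and appears unchanged as (S) in 4.

Step 2
Reactants: 4 (S)-1-(2,3,6-trimethoxyphenyl)propan-2-ol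
Product: 5 (S)-1-(2,3,6-trimethoxyphenyl)propan-2-yl acetate
Conditions: Ac2O, pyridine, DMAP (cat.), CH2Cl2, 0 °C to rt
Reagents that add atoms: acetic anhydride, CC(=O)OC(C)=O
Why: DMAP-catalysed O-acylation of a secondary alcohol forms only the O–acyl bond, so the configuration is retained.

Step 3
Reactants: 5 (S)-1-(2,3,6-trimethoxyphenyl)propan-2-yl acetate
Product: 6 (S)-1-(3-methoxy-1,4-benzoquinon-2-yl)propan-2-yl acetate
Conditions: (NH4)2Ce(NO3)6, MeCN–H2O, 0 °C
Reagents that add atoms: water, O
Why: In this ceric oxidative demethylation of a hydroquinone dimethyl ether only the para-related methoxy pair can become a p-quinone, so the third methoxy group stays as the enol ether next to the side chain and the acetate is inert to Ce(IV).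

Step 4
Reactants: 6 (S)-1-(3-methoxy-1,4-benzoquinon-2-yl)propan-2-yl acetate
Product: 8 (S)-1-(5-bromo-3-methoxy-1,4-benzoquinon-2-yl)propan-2-yl acetate, via trans-dibromide adduct 7 (not isolated)
Conditions: Br2 (1 equiv), AcOH–CH2Cl2, 0 °C, dark; then NaOAc, 0 °C to rt
Reagents that add atoms: bromine, BrBr
Why: Bromine addition to the only disubstituted quinone alkene (C5=C6) and E1cB dehydrobromination is the classical bromoquinone synthesis; in 7 the C5–H lies next to the C4 carbonyl, which unlike C1 is not weakened by the MeO–C3=C2–C1=O vinylogous ester, so this more acidic proton should leave with the C6 bromide and bromine stays on C5 (the same sense of elimination as in dibromides of peri-acyloxynaphthoquinones), while acetate is too weak a base to eliminate the side-chain ester.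

Step 5
Reactants: 9 methyl 4-methoxyacetoacetate
Product: 11 methyl (E)-3,4-dimethoxybut-2-enoate, via methyl 3,3,4-trimethoxybutanoate 10 (not isolated)
Conditions: HC(OMe)3, H2SO4 (cat.), MeOH, reflux; then distillation
Reagents that add atoms: trimethyl orthoformate, COC(OC)OC
Why: Acid-catalysed ketalisation with the orthoester, then thermal loss of methanol towards the conjugated β-methoxy enoate, is the standard enol etherification of acetoacetates and favours the (E) isomer, in which CH2OMe is cis to the ester.

Step 6
Reactants: 11 methyl (E)-3,4-dimethoxybut-2-enoate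
Product: 13 1,3,4-trimethoxy-1-(trimethylsilyloxy)buta-1,3-diene (alkene isomer mixture), via lithium dienolate 12 (not isolated)
Conditions: LDA (commercial solution), THF, −78 °C; then TMSCl, −78 °C to rt; non-aqueous work-up, used at once
Reagents that add atoms: chlorotrimethylsilane, C[Si](C)(C)Cl
Why: Kinetic γ-deprotonation of a β-alkoxy enoate (the CH2OMe group sits cis to the ester) gives the extended enolate, which silicon traps on oxygen, the usual preparation of Brassard-type vinylketene acetals.

Step 7
Reactants: 8 (S)-1-(5-bromo-3-methoxy-1,4-benzoquinon-2-yl)propan-2-yl acetate; 13 1,3,4-trimethoxy-1-(trimethylsilyloxy)buta-1,3-diene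
Product: 17 (S)-1-(8-hydroxy-2,5,6-trimethoxy-1,4-naphthoquinon-3-yl)propan-2-yl acetate, via bromo cycloadduct 14 (not isolated), via dihydronaphthoquinone acetal 15 (not isolated), via 8-O-silyl naphthoquinone 16 (not isolated)
Conditions: 13 (2 equiv), toluene, −40 °C to rt; then SiO2, moist CH2Cl2, rt
Reagents that add atoms: none
Why: The three donor oxygens at C1 and C3 of 13 outweigh the one at C4 and make C4 the nucleophilic terminus, so it bonds to the hydrogen-bearing alkene carbon of 8 (future C4a, bond C4a–C5) in a strongly asynchronous cycloaddition while the ketene acetal carbon closes on the bromine-bearing carbon (bond C8–C8a) to give 14. This is the Diels–Alder benzannulation of Brassard-type vinylketene acetals with haloquinones, and the one ring formed, the six-membered benzenoid ring, closes in the intermolecular [4+2] mode (in the stepwise limit, a Michael addition followed by six-membered closure of the bromo enolate onto the silyloxycarbenium carbon). In 14 the enolisable C4a–H has two β leaving groups, and bromide on C8a is far better than methoxide on C5, so HBr goes first and restores the C4a=C8a quinone bond (15); since C8 bears no hydrogen the C5 methoxy group then has no elimination partner, and aromatisation can only run by enolisation of C5–H and expulsion of methoxide from C8 (16), after which moist silica removes the silyl group. Orientation is the selectivity that counts, and it is secured twice in 8: bromine marks the carbon that receives the ketene acetal terminus, and the ring methoxy group weakens the carbonyl next to the side chain (future C4) as a vinylogous ester, so the other carbonyl (future C1) activates its β-carbon C4a for the first bond. Site selectivity follows from the second quinone alkene (C2=C3) being tetrasubstituted and donor-substituted. The four sp3 centres of 14 are all erased, no lasting stereocentre is made, and the neutral medium leaves the acetate and its (S) centre untouched.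

Step 8
Reactants: 17 (S)-1-(8-hydroxy-2,5,6-trimethoxy-1,4-naphthoquinon-3-yl)propan-2-yl acetate
Product: 18 (S)-1-(2,5,6,8-tetramethoxy-1,4-naphthoquinon-3-yl)propan-2-yl acetate
Conditions: MeI, Ag2O, CH2Cl2, rt, dark
Reagents that add atoms: iodomethane, CI
Why: Silver(I) oxide-promoted O-methylation is the usual way to alkylate a chelated peri-hydroxyquinone under nearly neutral conditions that spare the acetate.

Step 9
Reactants: 18 (S)-1-(2,5,6,8-tetramethoxy-1,4-naphthoquinon-3-yl)propan-2-yl acetate
Product: 20 (S)-1-(2-hydroxy-5,6,8-trimethoxy-1,4-naphthoquinon-3-yl)propan-2-yl acetate (CNP0321270.1), via lithium 2-oxidoquinone salt 19 (not isolated)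
Conditions: LiI, EtOAc, reflux, dark; then 1 M HCl
Reagents that add atoms: none
Why: This is the SN2 dealkylation of methyl esters by lithium iodide applied to the vinylogous ester at C2, whose leaving group (the anion of a vinylogous carboxylic acid) is much better than the aryloxides behind the C5, C6 and C8 methyl groups, while the acetate offers only a secondary carbon to iodide and the C–O stereocentre is not touched.

**Compound list**
1 | 1,2,4-trimethoxybenzene | COc1ccc(OC)c(OC)c1 | starting material
2 | (S)-propylene oxide | C[C@H]1CO1 | starting material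
3 | 2,3,6-trimethoxyphenyllithium | [Li]c1c(OC)ccc(OC)c1OC | intermediate
4 | (S)-1-(2,3,6-trimethoxyphenyl)propan-2-ol | COc1ccc(OC)c(OC)c1C[C@H](C)O | intermediate
5 | (S)-1-(2,3,6-trimethoxyphenyl)propan-2-yl acetate | COc1ccc(OC)c(OC)c1C[C@H](C)OC(C)=O | intermediate
6 | (S)-1-(3-methoxy-1,4-benzoquinon-2-yl)propan-2-yl acetate | O=C1C=CC(=O)C(C[C@H](C)OC(C)=O)=C1OC | intermediate
7 | (S)-1-(trans-4,5-dibromo-2-methoxy-3,6-dioxocyclohex-1-en-1-yl)propan-2-yl acetate (both trans diastereomers) | O=C1C(Br)C(Br)C(=O)C(C[C@H](C)OC(C)=O)=C1OC | intermediate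
8 | (S)-1-(5-bromo-3-methoxy-1,4-benzoquinon-2-yl)propan-2-yl acetate | O=C1C(Br)=CC(=O)C(C[C@H](C)OC(C)=O)=C1OC | intermediate
9 | methyl 4-methoxyacetoacetate | COCC(=O)CC(=O)OC | starting material
10 | methyl 3,3,4-trimethoxybutanoate | COCC(OC)(OC)CC(=O)OC | intermediate
11 | methyl (E)-3,4-dimethoxybut-2-enoate | COC/C(OC)=C\C(=O)OC | intermediate
12 | lithium dienolate of 11 | COC=C(OC)C=C(OC)[O-].[Li+] | intermediate
13 | 1,3,4-trimethoxy-1-(trimethylsilyloxy)buta-1,3-diene (alkene isomer mixture) | COC=C(OC)C=C(OC)O[Si](C)(C)C | intermediate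
14 | (S)-1-[8a-bromo-2,5,6,8-tetramethoxy-1,4-dioxo-8-(trimethylsilyloxy)-1,4,4a,5,8,8a-hexahydronaphthalen-3-yl]propan-2-yl acetate (ring diastereomers) | COC1=C(C[C@H](C)OC(C)=O)C(=O)C2C(OC)C(OC)=CC(OC)(O[Si](C)(C)C)C2(Br)C1=O | intermediate
15 | (S)-1-[2,5,6,8-tetramethoxy-1,4-dioxo-8-(trimethylsilyloxy)-1,4,5,8-tetrahydronaphthalen-3-yl]propan-2-yl acetate (ring diastereomers) | COC1=C(C[C@H](C)OC(C)=O)C(=O)C2=C(C1=O)C(OC)(O[Si](C)(C)C)C=C(OC)C2OC | intermediate
16 | (S)-1-[2,5,6-trimethoxy-8-(trimethylsilyloxy)-1,4-naphthoquinon-3-yl]propan-2-yl acetate | COc1cc(O[Si](C)(C)C)c2c(c1OC)C(=O)C(C[C@H](C)OC(C)=O)=C(OC)C2=O | intermediate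
17 | (S)-1-(8-hydroxy-2,5,6-trimethoxy-1,4-naphthoquinon-3-yl)propan-2-yl acetate | COc1cc(O)c2c(c1OC)C(=O)C(C[C@H](C)OC(C)=O)=C(OC)C2=O | intermediate
18 | (S)-1-(2,5,6,8-tetramethoxy-1,4-naphthoquinon-3-yl)propan-2-yl acetate | COc1cc(OC)c2c(c1OC)C(=O)C(C[C@H](C)OC(C)=O)=C(OC)C2=O | intermediate
19 | lithium salt of 20 (2-oxidoquinone) | COc1cc(OC)c2c(c1OC)C(=O)C(C[C@H](C)OC(C)=O)=C([O-])C2=O.[Li+] | intermediate
20 | (S)-1-(2-hydroxy-5,6,8-trimethoxy-1,4-naphthoquinon-3-yl)propan-2-yl acetate (CNP0321270.1) | COc1cc(OC)c2c(c1OC)C(=O)C(C[C@H](C)OC(C)=O)=C(O)C2=O | target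

**Step count**
- Total: 9 steps (steps 1–4 make the bromoquinone, steps 5–6 the diene, steps 7–9 join them and finish).
- Longest linear sequence: 7 steps (1, 2, 3, 4, 7, 8, 9).

**Steps most likely to fail**

**Step 7**
- What may go wrong:
  - The diene isomer whose terminal methoxy group points inward may cycloadd sluggishly.
  - The HBr released may protodesilylate the diene.
  - The C5 methoxy group may be lost by β-elimination from the primary adduct before bromide leaves.
- Fallback: it sets out from 8, rejoins the route at 18, and adds the C5 oxygen only after the ring is built.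
  - LDA/TMSCl on commercial methyl (E)-3-methoxybut-2-enoate would give the parent diene 1,3-dimethoxy-1-(trimethylsilyloxy)buta-1,3-diene F1, whose nucleophilic terminus is a plain CH2.
  - Its benzannulation with 8 would give (S)-1-(8-hydroxy-2,6-dimethoxy-1,4-naphthoquinon-3-yl)propan-2-yl acetate F2.
  - MeI/Ag2O would then give (S)-1-(2,6,8-trimethoxy-1,4-naphthoquinon-3-yl)propan-2-yl acetate F3.
  - A carbonyl-directed ruthenium(II)-catalysed C–H oxygenation ([RuCl2(p-cymene)]2, PhI(OCOCF3)2, TFA/TFAA) would follow. C5 is the only free peri position for it, and aqueous work-up would give (S)-1-(5-hydroxy-2,6,8-trimethoxy-1,4-naphthoquinon-3-yl)propan-2-yl acetate F4.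
  - A second MeI/Ag2O methylation leads to 18.

**Step 4**
- What may go wrong: the two protons of the dibromide may be discriminated poorly during loss of HBr. Bromine would then also end up next to the wrong carbonyl, which would reverse the orientation of the key step.
- Fallback: it sets out from 2, rejoins the route at 8, and fixes the bromine position with a phenol as directing group.
  - Commercial 2,4-dimethoxyphenol would be silylated (TIPSCl, imidazole) to (2,4-dimethoxyphenoxy)triisopropylsilane F5.
  - Lithiation between the two methoxy groups (n-BuLi, THF) and BF3-assisted opening of 2 would give (S)-1-[2,6-dimethoxy-3-(triisopropylsilyloxy)phenyl]propan-2-ol F6.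
  - Acetylation would give (S)-1-[2,6-dimethoxy-3-(triisopropylsilyloxy)phenyl]propan-2-yl acetate F7.
  - TBAF buffered with AcOH would free (S)-1-(3-hydroxy-2,6-dimethoxyphenyl)propan-2-yl acetate F8.
  - Amine-catalysed ortho-selective bromination (NBS, cat. i-Pr2NH, CH2Cl2) would place bromine beside the hydroxyl group, whose para position is blocked, to give (S)-1-(4-bromo-3-hydroxy-2,6-dimethoxyphenyl)propan-2-yl acetate F9.
  - Oxidation of this p-methoxyphenol (PhI(OAc)2, MeCN–H2O) gives 8.

**Step 9**
- What may go wrong: conversion may be slow, with competing cleavage of the chelating peri methoxy groups at C5 and C8. Prolonged heating may also eliminate acetic acid from the side chain.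
- Fallback: it sets out from 18, rejoins the route at 20, and replaces selective dealkylation by global hydrolysis and selective re-esterification.
  - Aqueous LiOH in THF would saponify the acetate and replace the C2 methoxy group by addition–elimination. Acidification would give 2-hydroxy-3-[(S)-2-hydroxypropyl]-5,6,8-trimethoxy-1,4-naphthoquinone F10.
  - Ac2O/pyridine would give (S)-1-(2-acetoxy-5,6,8-trimethoxy-1,4-naphthoquinon-3-yl)propan-2-yl acetate F11.
  - Its quinonoid enol acetate is a vinylogous anhydride and would be cleaved selectively by aqueous NaHCO3 in THF to give 20.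

**Further compounds**
F1 | step 7 | 1,3-dimethoxy-1-(trimethylsilyloxy)buta-1,3-diene | C=C(OC)C=C(OC)O[Si](C)(C)C
F2 | step 7 | (S)-1-(8-hydroxy-2,6-dimethoxy-1,4-naphthoquinon-3-yl)propan-2-yl acetate | COc1cc(O)c2c(c1)C(=O)C(C[C@H](C)OC(C)=O)=C(OC)C2=O
F3 | step 7 | (S)-1-(2,6,8-trimethoxy-1,4-naphthoquinon-3-yl)propan-2-yl acetate | COc1cc(OC)c2c(c1)C(=O)C(C[C@H](C)OC(C)=O)=C(OC)C2=O
F4 | step 7 | (S)-1-(5-hydroxy-2,6,8-trimethoxy-1,4-naphthoquinon-3-yl)propan-2-yl acetate | COc1cc(OC)c2c(c1O)C(=O)C(C[C@H](C)OC(C)=O)=C(OC)C2=O
F5 | step 4 | (2,4-dimethoxyphenoxy)triisopropylsilane | COc1ccc(O[Si](C(C)C)(C(C)C)C(C)C)c(OC)c1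
F6 | step 4 | (S)-1-[2,6-dimethoxy-3-(triisopropylsilyloxy)phenyl]propan-2-ol | COc1ccc(O[Si](C(C)C)(C(C)C)C(C)C)c(OC)c1C[C@H](C)O
F7 | step 4 | (S)-1-[2,6-dimethoxy-3-(triisopropylsilyloxy)phenyl]propan-2-yl acetate | COc1ccc(O[Si](C(C)C)(C(C)C)C(C)C)c(OC)c1C[C@H](C)OC(C)=O
F8 | step 4 | (S)-1-(3-hydroxy-2,6-dimethoxyphenyl)propan-2-yl acetate | COc1ccc(O)c(OC)c1C[C@H](C)OC(C)=O
F9 | step 4 | (S)-1-(4-bromo-3-hydroxy-2,6-dimethoxyphenyl)propan-2-yl acetate | COc1cc(Br)c(O)c(OC)c1C[C@H](C)OC(C)=O
F10 | step 9 | 2-hydroxy-3-[(S)-2-hydroxypropyl]-5,6,8-trimethoxy-1,4-naphthoquinone | COc1cc(OC)c2c(c1OC)C(=O)C(C[C@H](C)O)=C(O)C2=O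
F11 | step 9 | (S)-1-(2-acetoxy-5,6,8-trimethoxy-1,4-naphthoquinon-3-yl)propan-2-yl acetate | COc1cc(OC)c2c(c1OC)C(=O)C(C[C@H](C)OC(C)=O)=C(OC(C)=O)C2=O
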